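The [3]-ladderane core (tetracyclo[6.4.0.0(2,7).0(3,6)]dodecane numbering) is cut through its central cyclobutane, ring B (C-2, C-3, C-6, C-7), whose bonds C-2–C-3 and C-6–C-7 each join the cyclohexane-fused ring A (C-1, C-2, C-7, C-8) to the terminal ring C (C-3 to C-6). One CuOTf-catalysed [2+2] photocycloaddition makes both bonds, joining cyclobutene to the strained cyclobutene π-bond of an enantioenriched 3-alkylbicyclo[4.2.0]octa-3,7-diene that already carries the whole acetonide-protected glycerol ether chain; approach to the convex face gives the anti,anti ladder. That diene arises from a catalytic asymmetric Diels–Alder reaction of cyclobutenone with a 2-alkylbutadiene followed by a Shapiro reaction. Convex-face hydrogenation of the remaining cyclohexene finally sets the chain-bearing stereocentre.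

Key step: step 8

Assumption: in step 4 the sense of induction is taken from the α-C–H···O pre-transition-state model for 2-cycloalkenones bound to the oxazaborolidinium ion, by which the (R)-configured catalyst should give the (1R,6R) adduct; if the adduct proves antipodal, the (S)-catalyst is used and nothing else changes.

**Route**

Step 1
Reactants: 1 2,2-dimethyl-1,3-dioxan-5-ol; 2 1,8-dibromooctane
Product: 3 5-[(8-bromooctyl)oxy]-2,2-dimethyl-1,3-dioxane
Conditions: NaH (1.1 equiv), DMF, 0 °C; then 1,8-dibromooctane (4 equiv), Bu4NI (cat.), 0 °C to rt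
Reagents that add atoms: none
Why: Williamson ether synthesis, in which the sodium alkoxide of the secondary alcohol displaces one primary bromide by SN2 and the fourfold excess of the dibromide should suppress double alkylation; no stereocentre is involved.

Step 2
Reactants: 3 5-[(8-bromooctyl)oxy]-2,2-dimethyl-1,3-dioxane; 4 chloroprene
Product: 6 2,2-dimethyl-5-[(9-methylideneundec-10-en-1-yl)oxy]-1,3-dioxane, via alkylmagnesium bromide 5 (not isolated)
Conditions: Mg, THF, 40 °C; then chloroprene (2 equiv), Ni(dppp)Cl2 (2 mol %), THF, 0 °C to rt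
Reagents that add atoms: none
Why: Kumada–Corriu cross-coupling of a primary alkyl Grignard reagent with the alkenyl chloride of chloroprene, a standard entry to 2-alkylbuta-1,3-dienes, to which the ketal and ether are inert.

Step 3
Reactants: 7 3-bromocyclobutan-1-one
Product: 8 cyclobut-2-en-1-one
Conditions: n-Bu3N (1.05 equiv), neat, rt; vacuum transfer into a −78 °C trap, kept as a cold CH2Cl2 solution
Reagents that add atoms: none
Why: Amine-mediated dehydrobromination (E1cB) of the β-bromo ketone should give the volatile strained enone, which is separated from the ammonium salt by vacuum transfer.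

Step 4
Reactants: 6 2,2-dimethyl-5-[(9-methylideneundec-10-en-1-yl)oxy]-1,3-dioxane; 8 cyclobut-2-en-1-one
Product: 9 (1R,6R)-3-{8-[(2,2-dimethyl-1,3-dioxan-5-yl)oxy]octyl}bicyclo[4.2.0]oct-3-en-7-one
Conditions: cyclobut-2-en-1-one (1.5 equiv), (R)-3,3-diphenyl-1-(o-tolyl)tetrahydropyrrolo[1,2-c][1,3,2]oxazaborole (20 mol %), Tf2NH (18 mol %), CH2Cl2, −78 °C
Reagents that add atoms: none
Why: Catalytic enantioselective Diels–Alder reaction of a 2-cycloalkenone activated by a chiral oxazaborolidinium ion, in which suprafacial addition to the cyclic dienophile gives the cis ring fusion, the catalyst selects the enone face (C-1 and C-6) and the Lewis acid reinforces the "para" orientation that places the alkyl-bearing alkene carbon 1,4 to the carbonyl-bearing ring-fusion carbon.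

Step 5
Reactants: 9 (1R,6R)-3-{8-[(2,2-dimethyl-1,3-dioxan-5-yl)oxy]octyl}bicyclo[4.2.0]oct-3-en-7-one
Product: 10 4-methylbenzenesulfonohydrazone of 9 (1R,6R; C=N geometry not defined)
Conditions: TsNHNH2 (1.05 equiv), MeOH, rt
Reagents that add atoms: 4-methylbenzenesulfonohydrazide, Cc1ccc(cc1)S(=O)(=O)NN
Why: Condensation of the strained, reactive cyclobutanone with tosylhydrazide under neutral conditions should leave the ketal intact and cannot disturb the cis ring fusion.

Step 6
Reactants: 10 4-methylbenzenesulfonohydrazone of 9
Product: 12 (1R,6S)-3-{8-[(2,2-dimethyl-1,3-dioxan-5-yl)oxy]octyl}bicyclo[4.2.0]octa-3,7-diene, via alkenyllithium 11 (not isolated)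
Conditions: LDA (3 equiv), THF, −78 °C to rt; H2O quench
Reagents that add atoms: none
Why: Shapiro reaction, in which deprotonation of N–H and of the less substituted α-CH2 (C-8), loss of sulfinate and N2, and protonation of the cyclobutenyllithium should give the C-7/C-8 alkene without touching the two stereocentres.

Step 7
Reactants: 13 bromocyclobutane
Product: 14 cyclobutene
Conditions: KOtBu, DMSO, 70 °C; gas swept with N2 into a −78 °C trap
Reagents that add atoms: none
Why: E2 dehydrobromination in KOtBu/DMSO should deliver cyclobutene (bp about 2 °C), which leaves the mixture as it forms and is condensed for direct use.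

Step 8
Reactants: 12 (1R,6S)-3-{8-[(2,2-dimethyl-1,3-dioxan-5-yl)oxy]octyl}bicyclo[4.2.0]octa-3,7-diene; 14 cyclobutene
Product: 15 (1R,2S,3S,6R,7R,8S)-10-{8-[(2,2-dimethyl-1,3-dioxan-5-yl)oxy]octyl}tetracyclo[6.4.0.0(2,7).0(3,6)]dodec-10-ene
Conditions: (CuOTf)2·C6H6 (5 mol %), cyclobutene in fifteenfold excess, Et2O, hν 254 nm (quartz), −20 °C, diene at about 0.03 M
Reagents that add atoms: none
Why: CuOTf binds the two strained cyclobutene π-bonds of 12 and 14 in a bis(alkene) complex of monovalent copper, and 254 nm excitation of its charge-transfer band couples the coordinated alkenes in a [2π+2π] cycloaddition that forms the C-2–C-3 and C-6–C-7 bonds of 15 in one operation and releases the catalyst. The closest known reaction type is the Kochi–Salomon photocycloaddition of strained cycloalkenes, which dimerises cyclobutene-type alkenes to anti-ladderanes and gives mixed adducts when one alkene is used in excess. The one ring closed, the central cyclobutane (ring B), closes by intermolecular [2+2] cycloaddition that is suprafacial on both alkenes, so both of its new ring fusions are necessarily cis. The stereocentres C-2 and C-7 are set by approach of copper and cyclobutene to the convex face of the cis-fused bicycle, opposite the six-membered ring and fixed by the existing C-1 and C-8 centres, and C-3 and C-6 are set by the anti orientation of the CH2CH2 bridge of cyclobutene away from the existing four-membered ring, as in the cis-anti-cis dimers of this reaction. The step needs chemoselectivity for the cyclobutene over the trisubstituted cyclohexene π-bond, which the much stronger binding of strained cis-disubstituted alkenes to copper should secure, and cross- over homo-coupling, which the excess of 14 (its dimer is volatile) and the dilution of 12 should secure.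

Step 9
Reactants: 15 (1R,2S,3S,6R,7R,8S)-10-{8-[(2,2-dimethyl-1,3-dioxan-5-yl)oxy]octyl}tetracyclo[6.4.0.0(2,7).0(3,6)]dodec-10-ene
Product: 17 2-({8-[(1R,2S,3S,6R,7R,8S,10S)-tetracyclo[6.4.0.0(2,7).0(3,6)]dodecan-10-yl]octyl}oxy)propane-1,3-diol, via hydrogenated acetonide 16 (not isolated)
Conditions: [Ir(cod)(PCy3)(py)]PF6 (5 mol %), H2 (1 atm), CH2Cl2, 0 °C to rt; then MeOH, 1 M aq HCl, rt
Reagents that add atoms: none
Why: Homogeneous hydrogenation of the trisubstituted alkene should deliver H2 to the convex face of the cis-fused cyclohexene (the face of the two ring-fusion hydrogens, away from the folded ladderane), placing the octyl chain cis to the four-membered ring (10S) without hydrogenolysis of strained bonds, and acid-catalysed acetal cleavage in methanol then removes the isopropylidene group.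

**Compound list**

1 | 2,2-dimethyl-1,3-dioxan-5-ol | CC1(C)OCC(O)CO1 | starting material
2 | 1,8-dibromooctane | BrCCCCCCCCBr | starting material
3 | 5-[(8-bromooctyl)oxy]-2,2-dimethyl-1,3-dioxane | CC1(C)OCC(CO1)OCCCCCCCCBr | intermediate
4 | chloroprene (2-chlorobuta-1,3-diene) | C=CC(Cl)=C | starting material
5 | {8-[(2,2-dimethyl-1,3-dioxan-5-yl)oxy]octyl}magnesium bromide | CC1(C)OCC(CO1)OCCCCCCCC[Mg]Br | intermediate
6 | 2,2-dimethyl-5-[(9-methylideneundec-10-en-1-yl)oxy]-1,3-dioxane | CC1(C)OCC(CO1)OCCCCCCCCC(=C)C=C | intermediate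
7 | 3-bromocyclobutan-1-one | O=C1CC(Br)C1 | starting material
8 | cyclobut-2-en-1-one | O=C1CC=C1 | intermediate
9 | (1R,6R)-3-{8-[(2,2-dimethyl-1,3-dioxan-5-yl)oxy]octyl}bicyclo[4.2.0]oct-3-en-7-one (cis-fused) | CC1(C)OCC(CO1)OCCCCCCCCC1=CC[C@@H]2[C@H](C1)CC2=O | intermediate
10 | 4-methylbenzenesulfonohydrazone of 9 (1R,6R) | CC1(C)OCC(CO1)OCCCCCCCCC1=CC[C@@H]2[C@H](C1)CC2=NNS(=O)(=O)c1ccc(C)cc1 | intermediate
11 | 7-lithio derivative of 12 (cyclobutenyllithium) | CC1(C)OCC(CO1)OCCCCCCCCC1=CC[C@@H]2[C@H](C1)C=C2[Li] | intermediate
12 | (1R,6S)-3-{8-[(2,2-dimethyl-1,3-dioxan-5-yl)oxy]octyl}bicyclo[4.2.0]octa-3,7-diene (cis-fused) | CC1(C)OCC(CO1)OCCCCCCCCC1=CC[C@@H]2[C@H](C1)C=C2 | intermediate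
13 | bromocyclobutane | BrC1CCC1 | starting material
14 | cyclobutene | C1=CCC1 | intermediate
15 | (1R,2S,3S,6R,7R,8S)-10-{8-[(2,2-dimethyl-1,3-dioxan-5-yl)oxy]octyl}tetracyclo[6.4.0.0(2,7).0(3,6)]dodec-10-ene (all ring fusions cis, ladder anti,anti) | CC1(C)OCC(CO1)OCCCCCCCCC1=CC[C@@H]2[C@H](C1)[C@H]1[C@@H]3CC[C@@H]3[C@@H]21 | intermediate
16 | (1R,2S,3S,6R,7R,8S,10S)-10-{8-[(2,2-dimethyl-1,3-dioxan-5-yl)oxy]octyl}tetracyclo[6.4.0.0(2,7).0(3,6)]dodecane (chain cis to the four-membered ring on the cyclohexane) | CC1(C)OCC(CO1)OCCCCCCCC[C@H]1CC[C@@H]2[C@H](C1)[C@H]1[C@@H]3CC[C@@H]3[C@@H]21 | intermediate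
17 | 2-({8-[(1R,2S,3S,6R,7R,8S,10S)-tetracyclo[6.4.0.0(2,7).0(3,6)]dodecan-10-yl]octyl}oxy)propane-1,3-diol | OCC(CO)OCCCCCCCC[C@H]1CC[C@@H]2[C@H](C1)[C@H]1[C@@H]3CC[C@@H]3[C@@H]21 | target

**Step count**

Total steps: 9. Longest linear sequence: 7 (steps 1, 2, 4, 5, 6, 8, 9).

**Steps most likely to fail, with fallbacks**

1. Step 8. The risks are homo-coupling of either alkene in place of cross-coupling, stalling through competitive light absorption or through binding of copper by the ether oxygens, engagement of the cyclohexene π-bond, and incomplete anti selectivity. The fallback sets out from 10 and comes back at 15. It replaces the copper-templated union of two unactivated alkenes by an enoate–alkene photocycloaddition in which the bicycle itself carries the chromophore, so that only its cyclobutene π-bond is excited. The Shapiro reaction of 10 is run with n-BuLi in THF/TMEDA (−78 to 0 °C), and the alkenyllithium 11 is trapped at −78 °C with methyl chloroformate to give the cyclobutene ester F1. Irradiation of F1 at 300 nm in acetone (solvent and triplet sensitiser) at −20 °C with cyclobutene in tenfold excess should add cyclobutene to the convex face and give the ladderane ester F2. Saponification (LiOH, THF/MeOH/H2O, 50 °C) gives the acid F3. Esterification with N-hydroxypyridine-2-thione (DCC, DMAP, CH2Cl2, dark) gives the Barton ester F4. Visible-light irradiation of F4 with t-BuSH (Barton decarboxylation) replaces the carboxyl group by hydrogen, which the ring-fusion radical can accept only with cis ring fusion, to give 15.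

2. Step 4. The risks are loss of enantiomeric purity through incomplete "para" orientation (the "meta" adduct leads after step 6 to the enantiomer of 12), inhibition of the Lewis acid by the ketal and ether oxygens, and acid-induced polymerisation of the dienophile. The fallback sets out from 6 and 8 and comes back at 9. It separates ring construction from enantiocontrol. A ZnCl2-promoted Diels–Alder reaction in CH2Cl2 at 0 °C gives the racemic cis adduct, that is 9 together with its (1S,6S)-enantiomer F5. A ketoreductase chosen from a screening panel (NADPH, glucose/glucose dehydrogenase recycling, pH 7 buffer with DMSO) then reduces only F5 to the cyclobutanol F6. The unreacted 9 is separated from the alcohol by chromatography.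

3. Step 9. The risks are insufficient facial discrimination in hydrogen delivery to the remote trisubstituted alkene, which would give a C-10 epimer that is hard to separate, and alkene migration before reduction. The fallback sets out from 15 and comes back at 16. It uses a bulkier reagent and an isolable, separable intermediate. Hydroboration–oxidation (BH3·SMe2, THF, 0 °C; then NaOH, H2O2) adds H to C-10 and boron to C-11 syn from the convex face to give the secondary alcohol F7, whose minor diastereomer can be removed by chromatography. Xanthate formation (NaH, CS2, then MeI, THF) gives the xanthate F8. Barton–McCombie deoxygenation (Bu3SnH, AIBN, toluene, 80 °C) gives 16, which is converted into 17 by the acidic acetal cleavage of step 9.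

**Further compounds**

F1 | step 8 | methyl (1R,6R)-3-{8-[(2,2-dimethyl-1,3-dioxan-5-yl)oxy]octyl}bicyclo[4.2.0]octa-3,7-diene-7-carboxylate | CC1(C)OCC(CO1)OCCCCCCCCC1=CC[C@@H]2[C@H](C1)C=C2C(=O)OC
F2 | step 8 | 2-(methoxycarbonyl) derivative of 15 (ester at C-2, the ring-fusion carbon of rings A and B next to C-1) | CC1(C)OCC(CO1)OCCCCCCCCC1=CC[C@@H]2[C@H](C1)[C@H]1[C@@H]3CC[C@@H]3[C@@]21C(=O)OC
F3 | step 8 | 2-carboxylic acid corresponding to F2 | CC1(C)OCC(CO1)OCCCCCCCCC1=CC[C@@H]2[C@H](C1)[C@H]1[C@@H]3CC[C@@H]3[C@@]21C(=O)O
F4 | step 8 | 2-thioxopyridin-1(2H)-yl ester of F3 (Barton ester) | CC1(C)OCC(CO1)OCCCCCCCCC1=CC[C@@H]2[C@H](C1)[C@H]1[C@@H]3CC[C@@H]3[C@@]21C(=O)ON1C=CC=CC1=S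
F5 | step 4 | (1S,6S)-3-{8-[(2,2-dimethyl-1,3-dioxan-5-yl)oxy]octyl}bicyclo[4.2.0]oct-3-en-7-one (enantiomer of 9) | CC1(C)OCC(CO1)OCCCCCCCCC1=CC[C@H]2[C@@H](C1)CC2=O
F6 | step 4 | (1S,6S,7S)-3-{8-[(2,2-dimethyl-1,3-dioxan-5-yl)oxy]octyl}bicyclo[4.2.0]oct-3-en-7-ol | CC1(C)OCC(CO1)OCCCCCCCCC1=CC[C@H]2[C@@H](C1)C[C@@H]2O
F7 | step 9 | 11-hydroxy derivative of 16 (OH trans to the octyl chain) | CC1(C)OCC(CO1)OCCCCCCCC[C@H]1[C@H](O)C[C@@H]2[C@H](C1)[C@H]1[C@@H]3CC[C@@H]3[C@@H]21
F8 | step 9 | O-alkyl S-methyl dithiocarbonate (xanthate) of F7 | CC1(C)OCC(CO1)OCCCCCCCC[C@H]1[C@H](OC(=S)SC)C[C@@H]2[C@H](C1)[C@H]1[C@@H]3CC[C@@H]3[C@@H]21
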